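Book G first, before any rate: count what each mole of it costs in Q, then see what is left for D.

| setting | west | north-east | Tuesday's | Sunday's |
|---|---|---|---|---|
| Q | 0.050 M | 0.050 M | 0.050 M | 0.050 M |
| G | 3.4 mM | 7.5 mM | 5.00 mM | 5.00 mM |
| remark | run made earlier | run made earlier |  |  |
| time |  |  | 10 min | 25 min |

| run | time / min | Q / % | D / % |
|---|---|---|---|
| west | 1.00 | 74.5 | 0.7 |
| west | 3.00 | 48.3 | 2.9 |
| west | 5.00 | 31.8 | 11.0 |
| west | 8.00 | 14.9 | 29.7 |
| north-east | 1.00 | 69.2 | 0 |
| north-east | 3.00 | 44.1 | 2.7 |
| north-east | 5.00 | 30.5 | 7.6 |
| north-east | 8.00 | 15.8 | 21.8 |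

(readings scatter by 0.3 percentage points)

* which of these there is most of at the end, counted by the Q in it, Tuesday's (Q / D)
* which of these there is most of at the end, counted by the Q in it, Sunday's (Q / D)
* the largest of these amounts at the end, in percent of the Q charged, Tuesday's
* the largest of these amounts at the end, in percent of the Q charged, Sunday's

Open the ledger with G, the limiting reagent in Tuesday's and Sunday's flasks, where 5.00 mM stands against 0.050 M of Q. The first entry comes from the early end. At 1.00 min the north-east run, with more G, reads 69.2% of Q, less than the 74.5% of the west run. So enter, as my own working assumption, one Q lost for good per G.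

Call the toll the charged [G] divided by the charged [Q], the share of Q that G removes. It is 6.80% in the west run and 10.0% in Tuesday's and Sunday's flasks.

The second entry comes from the late end: subtract the toll from the whole charge, which puts the ceiling on D in those flasks at 90.0%.

Now join the ends. At 8.00 min the west run reads 44.6% as Q and D together, so, if its toll is paid in full by then, my count puts 48.6% in an unread pool. Close the books thus: D equals the ceiling less the Q and the pool still standing at that time.

The forecast names D in both flasks, with 38% (33% to 43%) on Tuesday's and 85% (77% to 91%) on Sunday's, saying “D approaches the ceiling of about 90%, say 85%”.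

The flask gives D on top both times: 36.9% against 8.87% of Q on Tuesday's, within the range, and 75.8% against 1.13% on Sunday's, 9.2 percentage points below the forecast.

    Q + D → 2 D (k = 0.490 M⁻¹ s⁻¹)
    Q → D (k = 4.00 × 10⁻⁵ s⁻¹)
    Q ⇌ J (K = 2.20, k = 0.00400 s⁻¹)
    Q + G → X (k = 0.640 M⁻¹ s⁻¹)

Sunday's X stands at 10.0%, the toll, with G down to 0.0328% of its charge, and J, the pool, holds 13.0%. Sunday's ceiling less that Q and J is its 75.8% of D. Take the neighbouring flask, Sunday's with 0.020 M of G: its toll is 40.0% and its ceiling 60.0%. It ends with X at 40.0%, Q at 2.18% and J at 15.3%, and its ceiling less that Q and J is the 42.5% of D it holds.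

The readings come from a simulation for an exercise.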